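**Retrosynthetic overview**
1. The acetyl group is unmasked last from a silyl-protected 1-hydroxyethyl group; the C-6 epoxyangelate and the C-2 angelate are put on before that by two mixed-anhydride (Yamaguchi) acylations.
2. The six-membered ring is formed last in the core sequence: C5–C6 bond by a type II carbonyl-ene cyclisation of an isopropenyl aldehyde, which gives the exocyclic methylene and the axial 6-OH in one step.
3. Key fragment union: C7–C7a bond by intermolecular Mukaiyama–Michael addition of the silyl ketene acetal of methyl isovalerate to (R)-4-isopropenylcyclopent-2-enone; a Mukaiyama aldol with acetaldehyde (C-1) and an L-Selectride reduction (C-2) complete a prostaglandin-type all-trans/cis array.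
4. The five-membered ring is bought: (R)-4-silyloxycyclopent-2-enone, with the C-3a substituent installed by cuprate addition/elimination.
5. (2S,3S)-Epoxyangelic acid comes from Sharpless epoxidation of angelyl alcohol and RuO4 oxidation.

Assumption: (R)-4-(TBSO)cyclopent-2-enone (the prostaglandin building block), methyl angelate and angelic acid are bought; TBS = tert-butyldimethylsilyl, TES = triethylsilyl.
Assumption: the carbinol carbon of the 1-hydroxyethyl group forms as a mixture of epimers, is carried as such and is erased in step 19, so SMILES leave it open; bicyclic compounds use the octahydro-1H-indene numbering of the target.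

**Step 1**
Reactants: 1 (R)-4-(TBS-oxy)cyclopent-2-en-1-one; 2 isopropenylmagnesium bromide
Product: 4 (3S,4R)-4-(TBS-oxy)-3-(prop-1-en-2-yl)cyclopentan-1-one, via TMS enol ether 3 (not isolated)
Conditions: CuBr·SMe2 (10 mol %), TMSCl, THF, −78 °C; then 1 M HCl, THF, 0 °C
Reagents that add atoms: chlorotrimethylsilane, C[Si](C)(C)Cl
Why: Copper-catalysed, TMSCl-accelerated conjugate addition delivers the isopropenyl group anti to the 4-silyloxy group (3,4-trans), which sets the future C-3a, and the TMS enol ether is hydrolysed on work-up.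

**Step 2**
Reactants: 4 (3S,4R)-4-(TBS-oxy)-3-(prop-1-en-2-yl)cyclopentan-1-one
Product: 5 (R)-4-(prop-1-en-2-yl)cyclopent-2-en-1-one
Conditions: DBU, CH2Cl2, 0 °C, short reaction time
Reagents that add atoms: none
Why: E1cB β-elimination of silanolate gives the conjugated enone (the PGE→PGA type dehydration) and leaves the γ-stereocentre untouched if kept cold and brief.

**Step 3**
Reactants: 6 methyl 3-methylbutanoate
Product: 7 (E)-tert-butyl[(1-methoxy-3-methylbut-1-en-1-yl)oxy]dimethylsilane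
Conditions: LDA (commercial solution), THF, −78 °C; TBSCl, DMPU, −78 °C → rt
Reagents that add atoms: tert-butyldimethylsilyl chloride, CC(C)(C)[Si](C)(C)Cl
Why: Kinetic ester enolisation in THF (Ireland model) gives the E(O)-enolate, which is trapped on oxygen as the (E)-silyl ketene acetal.

**Step 4** (key step)
Reactants: 5 (R)-4-(prop-1-en-2-yl)cyclopent-2-en-1-one; 7 (E)-silyl ketene acetal
Product: 8 methyl (2S)-2-[(1S,5R)-3-(TBS-oxy)-5-(prop-1-en-2-yl)cyclopent-2-en-1-yl]-3-methylbutanoate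
Conditions: TrSbCl6 (5 mol %), CH2Cl2, −78 °C; pyridine quench
Reagents that add atoms: none
Why: In this Mukaiyama–Michael addition the ketene acetal attacks the enone β-carbon anti to the 4-isopropenyl group (future trans ring fusion), an open antiperiplanar transition state is expected to place the isopropyl group anti to ring C-5 (anti adduct, 2S), and silyl transfer traps the regiodefined enol ether.

**Step 5**
Reactants: 8 TBS enol ether; 9 acetaldehyde
Product: 10 methyl (2S)-2-[(1S,2S,5R)-2-(1-hydroxyethyl)-3-oxo-5-(prop-1-en-2-yl)cyclopentyl]-3-methylbutanoate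
Conditions: BF3·OEt2, CH2Cl2, −78 °C
Reagents that add atoms: none
Why: The Mukaiyama aldol addition takes place at the enol-ether carbon anti to the neighbouring side chain, giving the 2,3-trans cyclopentanone (future C-1); the carbinol centre forms as a mixture that is erased later.

**Step 6**
Reactants: 10 β-hydroxy ketone
Product: 11 methyl (2S)-2-[(1S,2S,5R)-2-[1-(TBS-oxy)ethyl]-3-oxo-5-(prop-1-en-2-yl)cyclopentyl]-3-methylbutanoate
Conditions: TBSOTf, 2,6-lutidine, CH2Cl2, −78 °C
Reagents that add atoms: tert-butyldimethylsilyl triflate, CC(C)(C)[Si](C)(C)OS(=O)(=O)C(F)(F)F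
Why: Silyl triflate silylation at −78 °C protects the aldol hydroxyl under conditions too mild for retro-aldol or β-elimination.

**Step 7**
Reactants: 11 β-silyloxy ketone
Product: 12 methyl (2S)-2-[(1S,2R,3S,5R)-2-[1-(TBS-oxy)ethyl]-3-hydroxy-5-(prop-1-en-2-yl)cyclopentyl]-3-methylbutanoate
Conditions: L-Selectride, THF, −78 °C; aq. NH4Cl
Reagents that add atoms: none
Why: The bulky hydride attacks the cyclopentanone from the face opposite the adjacent side chain and gives the alcohol cis to it (the PGE→PGF2α selectivity), which sets the future C-2; the ester is untouched at −78 °C.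

**Step 8**
Reactants: 12 secondary alcohol
Product: 13 methyl (2S)-2-[(1S,2S,3S,5R)-2-[1-(TBS-oxy)ethyl]-5-(prop-1-en-2-yl)-3-(TES-oxy)cyclopentyl]-3-methylbutanoate
Conditions: TESOTf, 2,6-lutidine, CH2Cl2, −78 → 0 °C
Reagents that add atoms: triethylsilyl triflate, CC[Si](CC)(CC)OS(=O)(=O)C(F)(F)F
Why: Silyl triflate silylation of the hindered ring alcohol; TES is chosen because it can later be removed in the presence of the TBS ether.

**Step 9**
Reactants: 13 methyl ester
Product: 14 (2S)-2-[(1R,2S,3S,5R)-2-[1-(TBS-oxy)ethyl]-5-(prop-1-en-2-yl)-3-(TES-oxy)cyclopentyl]-3-methylbutan-1-ol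
Conditions: DIBAL-H (3 equiv), CH2Cl2, −78 → 0 °C; Rochelle salt
Reagents that add atoms: none
Why: Hydride reduction of the only ester to the primary alcohol leaves silyl ethers and the alkene alone and touches no stereocentre.

**Step 10**
Reactants: 14 primary alcohol
Product: 15 (2S)-2-[(1S,2S,3S,5R)-2-[1-(TBS-oxy)ethyl]-5-(prop-1-en-2-yl)-3-(TES-oxy)cyclopentyl]-3-methylbutanal
Conditions: Dess–Martin periodinane, NaHCO3, CH2Cl2, 0 °C → rt; used at once
Reagents that add atoms: none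
Why: Buffered Dess–Martin oxidation gives the α-branched aldehyde without epimerising the α-centre.

**Step 11**
Reactants: 15 isopropenyl aldehyde
Product: 16 (1S,2S,3aR,6R,7S,7aR)-1-[1-(TBS-oxy)ethyl]-4-methylidene-7-(propan-2-yl)-2-(TES-oxy)octahydro-1H-inden-6-ol
Conditions: Me2AlCl (2 equiv), CH2Cl2, −78 → −20 °C; cold 1 M HCl
Reagents that add atoms: none
Why: In this Lewis-acid-promoted type II intramolecular carbonyl-ene cyclisation the isopropenyl CH2 adds to the aldehyde through a chair-like bicyclic transition state with isopropyl equatorial and the aluminium-bound oxygen axial (it must reach a methyl hydrogen), which closes the trans-fused six-membered ring and gives the exocyclic methylene and the axial 6-OH cis to isopropyl (C-6).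

**Step 12**
Reactants: 17 methyl (Z)-2-methylbut-2-enoate (methyl angelate)
Product: 18 (Z)-2-methylbut-2-en-1-ol
Conditions: DIBAL-H (2.2 equiv), CH2Cl2, −78 → 0 °C
Reagents that add atoms: none
Why: 1,2-Reduction of the enoate gives the allylic alcohol with the Z geometry retained.

**Step 13**
Reactants: 18 (Z)-2-methylbut-2-en-1-ol
Product: 19 [(2R,3S)-2,3-dimethyloxiran-2-yl]methanol
Conditions: Ti(OiPr)4 (10 mol %), D-(−)-diisopropyl tartrate, t-BuOOH, 4 Å MS, CH2Cl2, −20 °C
Reagents that add atoms: tert-butyl hydroperoxide, CC(C)(C)OO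
Why: In the Sharpless asymmetric epoxidation the D-(−)-tartrate catalyst delivers oxygen to the face that gives the (2R,3S)-epoxy alcohol, and the Z geometry becomes the cis relation of CH2OH and the 3-methyl group.

**Step 14**
Reactants: 19 epoxy alcohol
Product: 20 (2S,3S)-2,3-dimethyloxirane-2-carboxylic acid
Conditions: RuCl3 (2 mol %), NaIO4, MeCN/EtOAc/H2O, rt
Reagents that add atoms: sodium periodate, [Na+].[O-]I(=O)(=O)=O
Why: Catalytic RuO4 oxidation takes the primary alcohol to the acid without opening the epoxide; C-2 changes from R to S only through CIP priorities.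

**Step 15**
Reactants: 16 bicyclic 6-alcohol; 20 (2S,3S)-epoxyangelic acid
Product: 22 (1S,2S,3aR,6R,7S,7aR)-1-[1-(TBS-oxy)ethyl]-4-methylidene-7-(propan-2-yl)-2-(TES-oxy)octahydro-1H-inden-6-yl (2S,3S)-2,3-dimethyloxirane-2-carboxylate, via epoxyangeloyl mixed anhydride 21 (not isolated)
Conditions: 20, 2,4,6-trichlorobenzoyl chloride, Et3N, toluene, rt; then 16, DMAP, 40 °C
Reagents that add atoms: 2,4,6-trichlorobenzoyl chloride, O=C(Cl)c1c(Cl)cc(Cl)cc1Cl
Why: In the Yamaguchi esterification DMAP attacks the mixed anhydride at the less hindered epoxy-acyl carbonyl and the acylpyridinium acylates the hindered axial alcohol with retention at every centre.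

**Step 16**
Reactants: 22 TES/TBS-protected epoxy ester
Product: 23 (1R,2S,3aR,6R,7S,7aR)-1-[1-(TBS-oxy)ethyl]-2-hydroxy-4-methylidene-7-(propan-2-yl)octahydro-1H-inden-6-yl (2S,3S)-2,3-dimethyloxirane-2-carboxylate
Conditions: HF·pyridine, pyridine, THF, 0 °C
Reagents that add atoms: none
Why: Buffered fluoride desilylation cleaves the secondary TES ether much faster than the TBS ether and spares the electron-poor glycidic ester.

**Step 17**
Reactants: 23 2-alcohol; 24 (Z)-2-methylbut-2-enoic acid (angelic acid)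
Product: 26 (1R,2S,3aR,6R,7S,7aR)-1-[1-(TBS-oxy)ethyl]-4-methylidene-2-[(Z)-2-methylbut-2-enoyloxy]-7-(propan-2-yl)octahydro-1H-inden-6-yl (2S,3S)-2,3-dimethyloxirane-2-carboxylate, via angeloyl mixed anhydride 25 (not isolated)
Conditions: 24, 2,4,6-trichlorobenzoyl chloride, Et3N, toluene, rt; then 23, 75 °C, no DMAP
Reagents that add atoms: 2,4,6-trichlorobenzoyl chloride, O=C(Cl)c1c(Cl)cc(Cl)cc1Cl
Why: Mixed-anhydride (Yamaguchi-type) acylation without a nucleophilic catalyst is the established way to make angelates without Z→E isomerisation to the tiglate.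

**Step 18**
Reactants: 26 TBS-protected diester
Product: 27 (1S,2S,3aR,6R,7S,7aR)-1-(1-hydroxyethyl)-4-methylidene-2-[(Z)-2-methylbut-2-enoyloxy]-7-(propan-2-yl)octahydro-1H-inden-6-yl (2S,3S)-2,3-dimethyloxirane-2-carboxylate
Conditions: HF·pyridine, pyridine, THF, 0 °C → rt
Reagents that add atoms: none
Why: Buffered, slightly acidic fluoride desilylation removes the last silyl ether without acyl migration, ester cleavage or epoxide opening.

**Step 19**
Reactants: 27 secondary alcohol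
Product: 28 target, (1R,2S,3aR,6R,7S,7aR)-1-acetyl-4-methylidene-2-[(Z)-2-methylbut-2-enoyloxy]-7-(propan-2-yl)octahydro-1H-inden-6-yl (2S,3S)-2,3-dimethyloxirane-2-carboxylate
Conditions: Dess–Martin periodinane, NaHCO3, CH2Cl2, rt
Reagents that add atoms: none
Why: Buffered Dess–Martin oxidation gives the methyl ketone without β-elimination of the angelate or epimerisation of C-1, whose configuration was fixed in step 5.

**Compound list**
1 | (R)-4-(TBS-oxy)cyclopent-2-en-1-one | CC(C)(C)[Si](C)(C)O[C@@H]1CC(=O)C=C1 | starting material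
2 | isopropenylmagnesium bromide | CC(=C)[Mg]Br | starting material
3 | (3S,4R)-4-(TBS-oxy)-3-(prop-1-en-2-yl)-1-(trimethylsilyloxy)cyclopent-1-ene | C[Si](C)(C)OC1=C[C@@H](C(C)=C)[C@H](O[Si](C)(C)C(C)(C)C)C1 | intermediate
4 | (3S,4R)-4-(TBS-oxy)-3-(prop-1-en-2-yl)cyclopentan-1-one | O=C1C[C@@H](C(C)=C)[C@H](O[Si](C)(C)C(C)(C)C)C1 | intermediate
5 | (R)-4-(prop-1-en-2-yl)cyclopent-2-en-1-one | O=C1C[C@@H](C(C)=C)C=C1 | intermediate
6 | methyl 3-methylbutanoate | COC(=O)CC(C)C | starting material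
7 | (E)-tert-butyl[(1-methoxy-3-methylbut-1-en-1-yl)oxy]dimethylsilane | CC(C)/C=C(\OC)O[Si](C)(C)C(C)(C)C | intermediate
8 | methyl (2S)-2-[(1S,5R)-3-(TBS-oxy)-5-(prop-1-en-2-yl)cyclopent-2-en-1-yl]-3-methylbutanoate | C1[C@@H](C(C)=C)[C@H]([C@H](C(C)C)C(=O)OC)C=C1O[Si](C)(C)C(C)(C)C | intermediate
9 | acetaldehyde | CC=O | starting material
10 | methyl (2S)-2-[(1S,2S,5R)-2-(1-hydroxyethyl)-3-oxo-5-(prop-1-en-2-yl)cyclopentyl]-3-methylbutanoate (carbinol epimers) | C1[C@@H](C(C)=C)[C@H]([C@H](C(C)C)C(=O)OC)[C@@H](C(C)O)C1=O | intermediate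
11 | methyl (2S)-2-[(1S,2S,5R)-2-[1-(TBS-oxy)ethyl]-3-oxo-5-(prop-1-en-2-yl)cyclopentyl]-3-methylbutanoate | C1[C@@H](C(C)=C)[C@H]([C@H](C(C)C)C(=O)OC)[C@@H](C(C)O[Si](C)(C)C(C)(C)C)C1=O | intermediate
12 | methyl (2S)-2-[(1S,2R,3S,5R)-2-[1-(TBS-oxy)ethyl]-3-hydroxy-5-(prop-1-en-2-yl)cyclopentyl]-3-methylbutanoate | C1[C@@H](C(C)=C)[C@H]([C@H](C(C)C)C(=O)OC)[C@@H](C(C)O[Si](C)(C)C(C)(C)C)[C@H]1O | intermediate
13 | methyl (2S)-2-[(1S,2S,3S,5R)-2-[1-(TBS-oxy)ethyl]-5-(prop-1-en-2-yl)-3-(TES-oxy)cyclopentyl]-3-methylbutanoate | C1[C@@H](C(C)=C)[C@H]([C@H](C(C)C)C(=O)OC)[C@@H](C(C)O[Si](C)(C)C(C)(C)C)[C@H]1O[Si](CC)(CC)CC | intermediate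
14 | (2S)-2-[(1R,2S,3S,5R)-2-[1-(TBS-oxy)ethyl]-5-(prop-1-en-2-yl)-3-(TES-oxy)cyclopentyl]-3-methylbutan-1-ol | C1[C@@H](C(C)=C)[C@H]([C@H](C(C)C)CO)[C@@H](C(C)O[Si](C)(C)C(C)(C)C)[C@H]1O[Si](CC)(CC)CC | intermediate
15 | (2S)-2-[(1S,2S,3S,5R)-2-[1-(TBS-oxy)ethyl]-5-(prop-1-en-2-yl)-3-(TES-oxy)cyclopentyl]-3-methylbutanal | C1[C@@H](C(C)=C)[C@H]([C@H](C(C)C)C=O)[C@@H](C(C)O[Si](C)(C)C(C)(C)C)[C@H]1O[Si](CC)(CC)CC | intermediate
16 | (1S,2S,3aR,6R,7S,7aR)-1-[1-(TBS-oxy)ethyl]-4-methylidene-7-(propan-2-yl)-2-(TES-oxy)octahydro-1H-inden-6-ol | C=C1C[C@@H](O)[C@@H](C(C)C)[C@@H]2[C@@H](C(C)O[Si](C)(C)C(C)(C)C)[C@@H](O[Si](CC)(CC)CC)C[C@@H]12 | intermediate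
17 | methyl (Z)-2-methylbut-2-enoate (methyl angelate) | COC(=O)/C(C)=C\C | starting material
18 | (Z)-2-methylbut-2-en-1-ol | OC/C(C)=C\C | intermediate
19 | [(2R,3S)-2,3-dimethyloxiran-2-yl]methanol | OC[C@@]1(C)O[C@H]1C | intermediate
20 | (2S,3S)-2,3-dimethyloxirane-2-carboxylic acid | OC(=O)[C@@]1(C)O[C@H]1C | intermediate
21 | (2S,3S)-2,3-dimethyloxirane-2-carboxylic 2,4,6-trichlorobenzoic anhydride | O=C(OC(=O)[C@@]1(C)O[C@H]1C)c1c(Cl)cc(Cl)cc1Cl | intermediate
22 | (1S,2S,3aR,6R,7S,7aR)-1-[1-(TBS-oxy)ethyl]-4-methylidene-7-(propan-2-yl)-2-(TES-oxy)octahydro-1H-inden-6-yl (2S,3S)-2,3-dimethyloxirane-2-carboxylate | C=C1C[C@@H](OC(=O)[C@@]2(C)O[C@H]2C)[C@@H](C(C)C)[C@@H]2[C@@H](C(C)O[Si](C)(C)C(C)(C)C)[C@@H](O[Si](CC)(CC)CC)C[C@@H]12 | intermediate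
23 | (1R,2S,3aR,6R,7S,7aR)-1-[1-(TBS-oxy)ethyl]-2-hydroxy-4-methylidene-7-(propan-2-yl)octahydro-1H-inden-6-yl (2S,3S)-2,3-dimethyloxirane-2-carboxylate | C=C1C[C@@H](OC(=O)[C@@]2(C)O[C@H]2C)[C@@H](C(C)C)[C@@H]2[C@@H](C(C)O[Si](C)(C)C(C)(C)C)[C@@H](O)C[C@@H]12 | intermediate
24 | (Z)-2-methylbut-2-enoic acid (angelic acid) | OC(=O)/C(C)=C\C | starting material
25 | (Z)-2-methylbut-2-enoic 2,4,6-trichlorobenzoic anhydride | O=C(OC(=O)/C(C)=C\C)c1c(Cl)cc(Cl)cc1Cl | intermediate
26 | (1R,2S,3aR,6R,7S,7aR)-1-[1-(TBS-oxy)ethyl]-4-methylidene-2-[(Z)-2-methylbut-2-enoyloxy]-7-(propan-2-yl)octahydro-1H-inden-6-yl (2S,3S)-2,3-dimethyloxirane-2-carboxylate | C=C1C[C@@H](OC(=O)[C@@]2(C)O[C@H]2C)[C@@H](C(C)C)[C@@H]2[C@@H](C(C)O[Si](C)(C)C(C)(C)C)[C@@H](OC(=O)/C(C)=C\C)C[C@@H]12 | intermediate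
27 | (1S,2S,3aR,6R,7S,7aR)-1-(1-hydroxyethyl)-4-methylidene-2-[(Z)-2-methylbut-2-enoyloxy]-7-(propan-2-yl)octahydro-1H-inden-6-yl (2S,3S)-2,3-dimethyloxirane-2-carboxylate | C=C1C[C@@H](OC(=O)[C@@]2(C)O[C@H]2C)[C@@H](C(C)C)[C@@H]2[C@@H](C(C)O)[C@@H](OC(=O)/C(C)=C\C)C[C@@H]12 | intermediate
28 | (1R,2S,3aR,6R,7S,7aR)-1-acetyl-4-methylidene-2-[(Z)-2-methylbut-2-enoyloxy]-7-(propan-2-yl)octahydro-1H-inden-6-yl (2S,3S)-2,3-dimethyloxirane-2-carboxylate | C=C1C[C@@H](OC(=O)[C@@]2(C)O[C@H]2C)[C@@H](C(C)C)[C@@H]2[C@@H](C(C)=O)[C@@H](OC(=O)/C(C)=C\C)C[C@@H]12 | target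

**Totals**
Total step count: 19. Longest linear sequence: 15 steps (1, 2, 4–11, 15–19); steps 3 and 12–14 are side branches.

**Three steps most likely to fail**

Step 4 (Mukaiyama–Michael). The trans addition to the ring is secure, but the configuration at the side-chain α-carbon (future C-7) rests on an open transition state, and the anti preference is an expectation, not a certainty for this hindered pair. Fallback, setting out from 5 and coming back at 15: a lithium-chelated three-component coupling. Enone 5 is treated at −78 °C with the lithium (Z)-enolate of 1-(3-methylbutanoyl)pyrrolidine (LDA, THF), whose geometry is fixed. The resulting cyclopentanone enolate is transmetallated with ZnCl2 and trapped with acetaldehyde to give hydroxy amide F1. TBSOTf/2,6-lutidine gives silyl ether F2, L-Selectride gives cis alcohol F3, and TESOTf gives bis-silyl ether F4. Cp2Zr(H)Cl (THF, rt) then reduces the tertiary amide directly to aldehyde 15.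

Step 11 (type II carbonyl-ene cyclisation). The hindered α-branched aldehyde may react sluggishly, the Lewis acid may attack the silyl ethers, and the axial-alcohol selectivity is argued from the transition-state model only. Fallback, setting out from 13 and coming back at 16: an intramolecular Nozaki–Hiyama allylation. Ene-type chlorination of the isopropenyl group of 13 (Ca(OCl)2, solid CO2, CH2Cl2/H2O, 0 °C) gives allylic chloride F5. DIBAL-H gives primary alcohol F6 and Dess–Martin oxidation gives aldehyde F7. CrCl2 (cat. NaI, THF, rt, high dilution) closes the ring through a closed chair-like allylchromium transition state, which again puts the oxygen axial, to give 16.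

Step 15 (acylation of the hindered axial 6-OH with an α-quaternary epoxy acid). Acyl transfer may stall. Fallback, setting out from 16 and coming back at 22: form the C6–O bond by SN2 instead. Buffered Dess–Martin oxidation of 16 gives β,γ-unsaturated ketone F8, which is used at once to avoid conjugation. NaBH4/CeCl3 (MeOH, −78 °C) gives the equatorial 6-epimer alcohol F9 by axial hydride delivery; any 16 formed alongside is separated and recycled. Mitsunobu reaction of F9 with acid 20 (PPh3, DIAD, toluene, 0 °C → rt) gives 22 with inversion, as in the menthol to neomenthyl ester inversion.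

**Further compounds**
F1 | step 4 | 1-{(2S)-2-[(1S,2S,5R)-2-(1-hydroxyethyl)-3-oxo-5-(prop-1-en-2-yl)cyclopentyl]-3-methylbutanoyl}pyrrolidine | C1[C@@H](C(C)=C)[C@H]([C@H](C(C)C)C(=O)N2CCCC2)[C@@H](C(C)O)C1=O
F2 | step 4 | TBS ether of F1 at the 1-hydroxyethyl group | C1[C@@H](C(C)=C)[C@H]([C@H](C(C)C)C(=O)N2CCCC2)[C@@H](C(C)O[Si](C)(C)C(C)(C)C)C1=O
F3 | step 4 | ring alcohol from F2, OH cis to the silyloxyethyl group | C1[C@@H](C(C)=C)[C@H]([C@H](C(C)C)C(=O)N2CCCC2)[C@@H](C(C)O[Si](C)(C)C(C)(C)C)[C@H]1O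
F4 | step 4 | TES ether of F3 (pyrrolidine amide analogue of 13) | C1[C@@H](C(C)=C)[C@H]([C@H](C(C)C)C(=O)N2CCCC2)[C@@H](C(C)O[Si](C)(C)C(C)(C)C)[C@H]1O[Si](CC)(CC)CC
F5 | step 11 | methyl (2S)-2-[(1S,2S,3S,5R)-2-[1-(TBS-oxy)ethyl]-5-(3-chloroprop-1-en-2-yl)-3-(TES-oxy)cyclopentyl]-3-methylbutanoate | C1[C@@H](C(CCl)=C)[C@H]([C@H](C(C)C)C(=O)OC)[C@@H](C(C)O[Si](C)(C)C(C)(C)C)[C@H]1O[Si](CC)(CC)CC
F6 | step 11 | primary alcohol from F5 (allylic chloride analogue of 14) | C1[C@@H](C(CCl)=C)[C@H]([C@H](C(C)C)CO)[C@@H](C(C)O[Si](C)(C)C(C)(C)C)[C@H]1O[Si](CC)(CC)CC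
F7 | step 11 | aldehyde from F6 (allylic chloride analogue of 15) | C1[C@@H](C(CCl)=C)[C@H]([C@H](C(C)C)C=O)[C@@H](C(C)O[Si](C)(C)C(C)(C)C)[C@H]1O[Si](CC)(CC)CC
F8 | step 15 | (1S,2S,3aR,7S,7aS)-1-[1-(TBS-oxy)ethyl]-4-methylidene-7-(propan-2-yl)-2-(TES-oxy)octahydro-6H-inden-6-one | C=C1CC(=O)[C@@H](C(C)C)[C@@H]2[C@@H](C(C)O[Si](C)(C)C(C)(C)C)[C@@H](O[Si](CC)(CC)CC)C[C@@H]12
F9 | step 15 | 6-epimer of 16 (equatorial 6-OH, trans to isopropyl) | C=C1C[C@H](O)[C@@H](C(C)C)[C@@H]2[C@@H](C(C)O[Si](C)(C)C(C)(C)C)[C@@H](O[Si](CC)(CC)CC)C[C@@H]12
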